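Friday's flask holds more free catalyst than Wednesday's and less racemization catalyst. Does its product come out less pure?

| flask | left-handed substrate | right-handed substrate | gas | free catalyst | racemization catalyst | remark | time |
|---|---|---|---|---|---|---|---|
| epsilon | 0.75 M | 0.75 M | 24 mM (held) | 25 mM | 1 mM | run made earlier |  |
| theta | 1 M | 1 M | 24 mM (held) | 25 mM | 1 mM | run made earlier |  |
| Wednesday's | 0.50 M | 0.50 M | 24 mM (held) | 25 mM | 1.0 mM |  | 5.0 h |
| Friday's | 0.50 M | 0.50 M | 24 mM (held) | 40 mM | 0.25 mM |  | 5.0 h |

| run | time / min | left-handed product / % | right-handed product / % | left-handed substrate / % |
|---|---|---|---|---|
| epsilon | 5.00 | 0 | 0 | 51.1 |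
| epsilon | 12.0 | 2.3 | 1.1 | 49.1 |
| epsilon | 25.0 | 4.0 | 2.1 | 47.3 |
| epsilon | 60.0 | 9.8 | 1.7 | 41.9 |
| theta | 5.00 | 0.1 | 0 | 49.2 |
| theta | 12.0 | 2.1 | 0 | 48.4 |
| theta | 25.0 | 3.6 | 0.7 | 46.9 |
| theta | 60.0 | 9.7 | 2.5 | 43.9 |

(each reading ± 1 percentage point)

- the winner by excess of left-handed product over right-handed product; "neither" if no more than 2 percentage points parts them (Wednesday's / Friday's / neither)
- excess of left-handed product over right-handed product at the end, Wednesday's
- excess of left-handed product over right-handed product at the end, Friday's

- free catalyst is single-handed; left-handed substrate and right-handed substrate are mirror images of each other, charged as a racemate, each of them at the stated concentration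
- the analysis behind the earlier runs scatters by 1 percentage point, standard deviation
- at the start none of the gas is in solution
- an excess is below zero if the other one leads
- no earlier run changes the charge of racemization catalyst; that part of a forecast is a guess
- no earlier run changes the charge of free catalyst; that part of a forecast is a guess

Excess here means left-handed product minus right-handed product, over both products.

Follow one substrate molecule. On the racemization catalyst it flips to its mirror image. On the free catalyst it is captured as product. If it flips often before capture, the two substrates stay equal, and each capture is a fresh draw at fixed odds, the selectivity factor.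

Two chemists dispute how often it flips. Both read the gap, right-handed substrate minus left-handed substrate, by balance at 60.0 min. The epsilon run gives 4.7 percentage points, and the theta run shows no gap. Without flipping, the gap would equal the product difference, 8.1 points and 7.2 points.

The second chemist takes the mean gap as real, so flipping is moderate and Friday's suffers. That is the forecast: Wednesday's, with 62% (52% to 71%) for Wednesday's and 56% (42% to 66%) for Friday's. In its words, “The imbalance builds”.

The first chemist reckons otherwise. The mean of the two gaps, 2.3 points, carries a scatter near 1.7 points, so flipping may be far faster. She carries the fork shift, the change in flips per capture from Wednesday's to Friday's, reckoned from [racemization catalyst]/[free catalyst]: 0.156. This assumes rates scale with catalyst, which is a guess. If flips per capture stay well above unity after that shift, the odds hold, and she says neither.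

The flask gives neither: 48.6% for Wednesday's and 47.9% for Friday's.

    reagent + free catalyst + left-handed substrate → free catalyst + left-handed product (k = 9.00 L² mol⁻² min⁻¹)
    reagent + free catalyst + right-handed substrate → free catalyst + right-handed product (k = 3.10 L² mol⁻² min⁻¹)
    left-handed substrate + racemization catalyst ⇌ right-handed substrate + racemization catalyst, rate k3*[racemization catalyst]*[left-handed substrate] forward; the back reaction follows from the equilibrium constant (k = 370 L mol⁻¹ min⁻¹)
    gas ⇌ reagent, rate k4*(csat - [reagent]) (kL = 0.400 min⁻¹)

With flipping removed, Friday's trails Wednesday's by 6.4 points, and that is the region of the forecast's view. With flipping on, a left-handed substrate molecule in Wednesday's flips 79.5 times per capture at 5.00 h, counting the forward step. The fork shift puts Friday's at 12.4.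

In a neighbour of Wednesday's with 6.30 mM free catalyst, the shift is 3.97, against Friday's 0.156. Taking Wednesday's [reagent], that means about 316 flips per capture, so the odds should stand. That neighbour gives 48.7%, from 16.5% left-handed product and 5.69% right-handed product.

All runs are calculated on assumed constants; scatter was added.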